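**Retrosynthetic overview**

1. 22 ⇐ 21 (BBr3 global deprotection) ⇐ 19 (ortho-lithiation/CO2 places the carboxyl on C2 of ring A) ⇐ diol 18 ⇐ ester 17.
2. 17 ⇐ iodo-enoate 16 by the key step: the C7–C8 bond of ring B (C8 = benzylic ring CH bearing the side chain, C7 = the ring CH2 next to it) is made by a photoenzymatic 6-exo radical cyclisation that also sets C8 and C2'.
3. Enabling feature: C8 directly carries side-chain carbon C2', which bears a CH2OH. At the ester oxidation level C8=C2' is an α-alkyl cinnamate whose β-carbon C8 closes a six-membered ring with C7 through C6, C5, C4a and C8a. A C7 radical therefore closes ring B and leaves a prochiral α-ester radical at C2' for an ene-reductase to quench; the peri pair C5-methyl/C4-methoxy biases the face at C8.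
4. 16 ⇐ vinyl bromide 7 + alkylborane 14 (B-alkyl Suzuki–Miyaura); 7 ⇐ aldehyde 6 ⇐ arene 5 (Rieche formylation) ⇐ ester 3 ⇐ boronic acid 1 + crotonate 2 (rhodium-catalysed asymmetric conjugate addition sets C5).
5. 14 ⇐ pivalate 13 ⇐ Evans allylation of imide 8 (sets C6'). Ring order: ring A is bought; ring B is the only ring made (step 11).

Key step: step 11

Assumption: locants follow the target named as a 5,6,7,8-tetrahydronaphthalene-2-carboxylic acid (primed locants = heptan-2-yl side chain; ring A = benzene ring, ring B = saturated ring); the sense of induction of (S)-BINAP and of the ene-reductase variant is taken from the accepted models and from a screened panel.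

**Route**

Step 1
Reactants: 1 (2,3-dimethoxyphenyl)boronic acid; 2 propan-2-yl (2E)-but-2-enoate
Product: 3 propan-2-yl (3R)-3-(2,3-dimethoxyphenyl)butanoate
Conditions: Rh(acac)(C2H4)2 (3 mol %), (S)-BINAP, 1 (3 equiv), dioxane/H2O 10:1, 100 °C
Reagents that add atoms: none
Why: Rhodium-catalysed asymmetric 1,4-addition of an arylboronic acid to an enoate (Hayashi–Miyaura reaction); with (S)-BINAP the aryl–rhodium species should add to the face of the E-crotonate that gives the 3R ester, which fixes the benzylic methyl stereocentre (C5 of the target).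

Step 2
Reactants: 3 propan-2-yl (3R)-3-(2,3-dimethoxyphenyl)butanoate
Product: 4 (3R)-3-(2,3-dimethoxyphenyl)butan-1-ol
Conditions: LiAlH4, THF, 0 °C → rt
Reagents that add atoms: none
Why: LiAlH4 reduction of an ester to the primary alcohol; the stereocentre is not touched.

Step 3
Reactants: 4 (3R)-3-(2,3-dimethoxyphenyl)butan-1-ol
Product: 5 1-[(2R)-4-chlorobutan-2-yl]-2,3-dimethoxybenzene
Conditions: SOCl2, DMF (cat.), CH2Cl2, 0 → 40 °C
Reagents that add atoms: thionyl chloride O=S(Cl)Cl
Why: Chlorodehydroxylation of a primary alcohol through its chlorosulfite; the chloride is an inert placeholder for the later iodide and should survive the Lewis acid, ylide and palladium steps.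

Step 4
Reactants: 5 1-[(2R)-4-chlorobutan-2-yl]-2,3-dimethoxybenzene
Product: 6 2-[(2R)-4-chlorobutan-2-yl]-3,4-dimethoxybenzaldehyde
Conditions: Cl2CHOMe, TiCl4, CH2Cl2, −78 → 0 °C; then H2O
Reagents that add atoms: dichloromethyl methyl ether COC(Cl)Cl; water O
Why: Rieche formylation; the methoxy group meta to the side chain is the only one free to lie in the ring plane and should direct the electrophile to its para position, the carbon ortho to the side chain (as in the formylation of 2,3-dimethoxytoluene).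

Step 5
Reactants: 6 2-[(2R)-4-chlorobutan-2-yl]-3,4-dimethoxybenzaldehyde
Product: 7 methyl (2Z)-2-bromo-3-{2-[(2R)-4-chlorobutan-2-yl]-3,4-dimethoxyphenyl}prop-2-enoate
Conditions: Ph3P=CHCO2Me, NBS, CH2Cl2, −20 °C; then 6, rt → 40 °C
Reagents that add atoms: methyl (triphenyl-λ5-phosphanylidene)acetate COC(=O)C=P(c1ccccc1)(c1ccccc1)c1ccccc1; N-bromosuccinimide O=C1CCC(=O)N1Br
Why: Wittig olefination with the stabilised bromo ylide made in the flask by brominating the ester ylide; the ester should end trans to the aryl group (Z bromoalkene), and the geometry is not stereochemically relevant later because C2' becomes a radical.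

Step 6
Reactants: 8 (4R)-4-benzyl-3-propanoyl-1,3-oxazolidin-2-one; 9 3-iodoprop-1-ene
Product: 11 (4R)-4-benzyl-3-[(2S)-2-methylpent-4-enoyl]-1,3-oxazolidin-2-one, via sodium Z-enolate 10 (not isolated)
Conditions: NaN(SiMe3)2, THF, −78 °C; then 9, −78 → −45 °C
Reagents that add atoms: none
Why: Evans alkylation: the chelated sodium Z-enolate is allylated on the face opposite the benzyl group of the 4R auxiliary, which sets the 2S centre (C6' of the target).

Step 7
Reactants: 11 (4R)-4-benzyl-3-[(2S)-2-methylpent-4-enoyl]-1,3-oxazolidin-2-one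
Product: 12 (2S)-2-methylpent-4-en-1-ol
Conditions: LiBH4, Et2O, MeOH (1 equiv), 0 °C
Reagents that add atoms: none
Why: Reductive cleavage of the N-acyl oxazolidinone with LiBH4 gives the primary alcohol without enolising the α-stereocentre and returns the auxiliary.

Step 8
Reactants: 12 (2S)-2-methylpent-4-en-1-ol
Product: 13 (2S)-2-methylpent-4-en-1-yl 2,2-dimethylpropanoate
Conditions: t-BuCOCl, pyridine, DMAP (cat.), CH2Cl2, 0 °C → rt
Reagents that add atoms: 2,2-dimethylpropanoyl chloride CC(C)(C)C(=O)Cl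
Why: Acylation of a primary alcohol; the pivalate should resist the aqueous base of the coupling and is removed without an extra step in the later LiAlH4 reduction.

Step 9
Reactants: 13 (2S)-2-methylpent-4-en-1-yl 2,2-dimethylpropanoate; 7 methyl (2Z)-2-bromo-3-{2-[(2R)-4-chlorobutan-2-yl]-3,4-dimethoxyphenyl}prop-2-enoate
Product: 15 methyl (2E,6S)-2-({2-[(2R)-4-chlorobutan-2-yl]-3,4-dimethoxyphenyl}methylidene)-7-[(2,2-dimethylpropanoyl)oxy]-6-methylheptanoate, via alkylborane 14 (not isolated)
Conditions: 13, 9-BBN dimer, THF, 0 °C → rt; then 7, PdCl2(dppf), AsPh3, Cs2CO3, DMF/THF/H2O, rt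
Reagents that add atoms: none
Why: Anti-Markovnikov hydroboration of the terminal alkene with 9-BBN followed by B-alkyl Suzuki–Miyaura coupling with the vinyl bromide, which proceeds with retention of alkene geometry and should leave the primary alkyl chloride untouched.

Step 10
Reactants: 15 methyl (2E,6S)-2-({2-[(2R)-4-chlorobutan-2-yl]-3,4-dimethoxyphenyl}methylidene)-7-[(2,2-dimethylpropanoyl)oxy]-6-methylheptanoate
Product: 16 methyl (2E,6S)-2-({2-[(2R)-4-iodobutan-2-yl]-3,4-dimethoxyphenyl}methylidene)-7-[(2,2-dimethylpropanoyl)oxy]-6-methylheptanoate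
Conditions: NaI (10 equiv), butan-2-one, 80 °C, dark
Reagents that add atoms: sodium iodide [Na+].[I-]
Why: Finkelstein halide exchange (SN2) driven by precipitation of NaCl; it turns the placeholder chloride into the iodide needed for single-electron reduction.

Step 11
Reactants: 16 methyl (2E,6S)-2-({2-[(2R)-4-iodobutan-2-yl]-3,4-dimethoxyphenyl}methylidene)-7-[(2,2-dimethylpropanoyl)oxy]-6-methylheptanoate
Product: 17 methyl (2S,6S)-2-[(1S,4R)-5,6-dimethoxy-4-methyl-1,2,3,4-tetrahydronaphthalen-1-yl]-7-[(2,2-dimethylpropanoyl)oxy]-6-methylheptanoate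
Conditions: flavin mononucleotide-dependent ene-reductase of the Old Yellow Enzyme family (variant chosen by screening a panel), NADP+ (cat.), glucose dehydrogenase, D-glucose, KH2PO4/K2HPO4 buffer pH 8.0, 10 vol % DMSO, cyan LEDs (about 497 nm), 25 °C, N2
Reagents that add atoms: none
Why: Proposed new method: in the active site the flavin hydroquinone (kept reduced by NADPH, glucose dehydrogenase and glucose) forms a charge-transfer complex with the primary iodide of 16, light-driven single-electron transfer expels iodide, the C7 radical adds to the cinnamate β-carbon C8 and the flavin semiquinone returns a hydrogen atom to the resulting α-ester radical at C2'. The closest known reaction type is the ene-reductase photoenzymatic reductive cyclisation of unactivated alkyl iodides onto tethered electron-poor alkenes with stereodetermining hydrogen-atom transfer from flavin, extended here to a β-aryl α-alkyl enoate and to two new stereocentres. Ring B closes in the 6-exo-trig mode. C8 is under substrate control: in the half-chair transition state the C5 methyl is pseudoaxial to escape the peri C4 methoxy and the enoate arm is pseudoaxial to escape the peri C1–H, which is the 5,8-trans (5R,8S) arrangement. C2' is under enzyme control, the protein exposing one face of the planar α-ester radical to N5–H of the semiquinone (the variant that gives 2'S is picked from the panel). The step needs attack at C8 (6-exo) and not at C2' (7-endo) and ring closure before reduction of the C7 radical or hydride reduction of the alkene: the nucleophilic primary radical is polarity-matched to the ester β-carbon, only the tertiary α-ester radical is quenched fast by the semiquinone, and trisubstituted mono-ester alkenes are poor substrates of the native hydride pathway.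

Step 12
Reactants: 17 methyl (2S,6S)-2-[(1S,4R)-5,6-dimethoxy-4-methyl-1,2,3,4-tetrahydronaphthalen-1-yl]-7-[(2,2-dimethylpropanoyl)oxy]-6-methylheptanoate
Product: 18 (2S,6S)-2-[(1S,4R)-5,6-dimethoxy-4-methyl-1,2,3,4-tetrahydronaphthalen-1-yl]-6-methylheptane-1,7-diol
Conditions: LiAlH4, THF, 0 °C → rt
Reagents that add atoms: none
Why: LiAlH4 reduction of the methyl ester and reductive cleavage of the pivalate in one operation; the α-stereocentre should not enolise under these conditions.

Step 13
Reactants: 18 (2S,6S)-2-[(1S,4R)-5,6-dimethoxy-4-methyl-1,2,3,4-tetrahydronaphthalen-1-yl]-6-methylheptane-1,7-diol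
Product: 19 (1S,4R)-1-[(2S,6S)-1,7-bis{[tert-butyl(dimethyl)silyl]oxy}-6-methylheptan-2-yl]-5,6-dimethoxy-4-methyl-1,2,3,4-tetrahydronaphthalene
Conditions: TBSCl (2.5 equiv), imidazole, DMF, rt
Reagents that add atoms: tert-butyl(chloro)dimethylsilane CC(C)(C)[Si](C)(C)Cl
Why: Silylation of the two primary alcohols to mask their acidic protons before the organolithium step.

Step 14
Reactants: 19 (1S,4R)-1-[(2S,6S)-1,7-bis{[tert-butyl(dimethyl)silyl]oxy}-6-methylheptan-2-yl]-5,6-dimethoxy-4-methyl-1,2,3,4-tetrahydronaphthalene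
Product: 21 (5R,8S)-8-[(2S,6S)-1,7-bis{[tert-butyl(dimethyl)silyl]oxy}-6-methylheptan-2-yl]-3,4-dimethoxy-5-methyl-5,6,7,8-tetrahydronaphthalene-2-carboxylic acid, via aryllithium 20 (not isolated)
Conditions: n-BuLi, TMEDA, Et2O, 0 °C → rt; then CO2, −78 °C → rt; then dilute HCl to pH 3, 0 °C
Reagents that add atoms: carbon dioxide O=C=O
Why: Directed ortho-metalation: the methoxy group with a free ortho position directs lithiation to the only aromatic C–H next to an oxygen substituent, and carboxylation of the aryllithium gives the benzoic acid.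

Step 15
Reactants: 21 (5R,8S)-8-[(2S,6S)-1,7-bis{[tert-butyl(dimethyl)silyl]oxy}-6-methylheptan-2-yl]-3,4-dimethoxy-5-methyl-5,6,7,8-tetrahydronaphthalene-2-carboxylic acid
Product: 22 (5R,8S)-8-[(2S,6S)-1,7-dihydroxy-6-methylheptan-2-yl]-3,4-dihydroxy-5-methyl-5,6,7,8-tetrahydronaphthalene-2-carboxylic acid
Conditions: BBr3 (8 equiv), CH2Cl2, −78 → 0 °C; then H2O
Reagents that add atoms: none
Why: Lewis-acid ether cleavage: BBr3 should demethylate both aryl methyl ethers (helped by the neighbouring carboxyl and by catechol borate formation) and cleave both silyl ethers to borates that hydrolyse to the alcohols on work-up, the temperature being held at or below 0 °C so that the alkyl borates do not collapse to bromides.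

**Compound list**

1 | (2,3-dimethoxyphenyl)boronic acid | COc1cccc(B(O)O)c1OC | starting material
2 | propan-2-yl (2E)-but-2-enoate | C/C=C/C(=O)OC(C)C | starting material
3 | propan-2-yl (3R)-3-(2,3-dimethoxyphenyl)butanoate | CC(C)OC(=O)C[C@@H](C)c1cccc(OC)c1OC | intermediate
4 | (3R)-3-(2,3-dimethoxyphenyl)butan-1-ol | OCC[C@@H](C)c1cccc(OC)c1OC | intermediate
5 | 1-[(2R)-4-chlorobutan-2-yl]-2,3-dimethoxybenzene | ClCC[C@@H](C)c1cccc(OC)c1OC | intermediate
6 | 2-[(2R)-4-chlorobutan-2-yl]-3,4-dimethoxybenzaldehyde | ClCC[C@@H](C)c1c(C=O)ccc(OC)c1OC | intermediate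
7 | methyl (2Z)-2-bromo-3-{2-[(2R)-4-chlorobutan-2-yl]-3,4-dimethoxyphenyl}prop-2-enoate | ClCC[C@@H](C)c1c(/C=C(\Br)C(=O)OC)ccc(OC)c1OC | intermediate
8 | (4R)-4-benzyl-3-propanoyl-1,3-oxazolidin-2-one | CCC(=O)N1[C@H](Cc2ccccc2)COC1=O | starting material
9 | 3-iodoprop-1-ene | C=CCI | starting material
10 | sodium Z-enolate of 8 | C/C=C(\[O-])N1[C@H](Cc2ccccc2)COC1=O.[Na+] | intermediate (not isolated)
11 | (4R)-4-benzyl-3-[(2S)-2-methylpent-4-enoyl]-1,3-oxazolidin-2-one | C[C@H](C(=O)N1[C@H](Cc2ccccc2)COC1=O)CC=C | intermediate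
12 | (2S)-2-methylpent-4-en-1-ol | C[C@H](CO)CC=C | intermediate
13 | (2S)-2-methylpent-4-en-1-yl 2,2-dimethylpropanoate | C[C@H](COC(=O)C(C)(C)C)CC=C | intermediate
14 | (2S)-5-(9-borabicyclo[3.3.1]nonan-9-yl)-2-methylpentyl 2,2-dimethylpropanoate | C[C@H](COC(=O)C(C)(C)C)CCCB1C2CCCC1CCC2 | intermediate (not isolated)
15 | methyl (2E,6S)-2-({2-[(2R)-4-chlorobutan-2-yl]-3,4-dimethoxyphenyl}methylidene)-7-[(2,2-dimethylpropanoyl)oxy]-6-methylheptanoate | C[C@H](COC(=O)C(C)(C)C)CCC/C(C(=O)OC)=C\c1ccc(OC)c(OC)c1[C@H](C)CCCl | intermediate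
16 | methyl (2E,6S)-2-({2-[(2R)-4-iodobutan-2-yl]-3,4-dimethoxyphenyl}methylidene)-7-[(2,2-dimethylpropanoyl)oxy]-6-methylheptanoate | C[C@H](COC(=O)C(C)(C)C)CCC/C(C(=O)OC)=C\c1ccc(OC)c(OC)c1[C@H](C)CCI | intermediate
17 | methyl (2S,6S)-2-[(1S,4R)-5,6-dimethoxy-4-methyl-1,2,3,4-tetrahydronaphthalen-1-yl]-7-[(2,2-dimethylpropanoyl)oxy]-6-methylheptanoate | C[C@H](COC(=O)C(C)(C)C)CCC[C@H](C(=O)OC)[C@@H]1CC[C@@H](C)c2c1ccc(OC)c2OC | intermediate
18 | (2S,6S)-2-[(1S,4R)-5,6-dimethoxy-4-methyl-1,2,3,4-tetrahydronaphthalen-1-yl]-6-methylheptane-1,7-diol | C[C@H](CO)CCC[C@H](CO)[C@@H]1CC[C@@H](C)c2c1ccc(OC)c2OC | intermediate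
19 | (1S,4R)-1-[(2S,6S)-1,7-bis{[tert-butyl(dimethyl)silyl]oxy}-6-methylheptan-2-yl]-5,6-dimethoxy-4-methyl-1,2,3,4-tetrahydronaphthalene | C[C@H](CO[Si](C)(C)C(C)(C)C)CCC[C@H](CO[Si](C)(C)C(C)(C)C)[C@@H]1CC[C@@H](C)c2c1ccc(OC)c2OC | intermediate
20 | [(5R,8S)-8-[(2S,6S)-1,7-bis{[tert-butyl(dimethyl)silyl]oxy}-6-methylheptan-2-yl]-3,4-dimethoxy-5-methyl-5,6,7,8-tetrahydronaphthalen-2-yl]lithium | C[C@H](CO[Si](C)(C)C(C)(C)C)CCC[C@H](CO[Si](C)(C)C(C)(C)C)[C@@H]1CC[C@@H](C)c2c1cc([Li])c(OC)c2OC | intermediate (not isolated)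
21 | (5R,8S)-8-[(2S,6S)-1,7-bis{[tert-butyl(dimethyl)silyl]oxy}-6-methylheptan-2-yl]-3,4-dimethoxy-5-methyl-5,6,7,8-tetrahydronaphthalene-2-carboxylic acid | C[C@H](CO[Si](C)(C)C(C)(C)C)CCC[C@H](CO[Si](C)(C)C(C)(C)C)[C@@H]1CC[C@@H](C)c2c1cc(C(=O)O)c(OC)c2OC | intermediate
22 | (5R,8S)-8-[(2S,6S)-1,7-dihydroxy-6-methylheptan-2-yl]-3,4-dihydroxy-5-methyl-5,6,7,8-tetrahydronaphthalene-2-carboxylic acid | C[C@H](CO)CCC[C@H](CO)[C@@H]1CC[C@@H](C)c2c1cc(C(=O)O)c(O)c2O | target

**Step count**

Total step count: 15. Longest linear sequence: 12 steps (steps 1–5 and 9–15, from boronic acid 1).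

**Steps most likely to fail**

1. Step 11 (proposed new method). The bulky substrate may not bind productively, the C7 radical may be reduced before ring closure, or the hydrogen atom may be delivered to the wrong face at C2'. The fallback uses known auxiliary chemistry, sets out from aldehyde 6 and comes back at diol 18. Horner–Wadsworth–Emmons reaction of 6 with diethyl {2-[(4S)-4-benzyl-2-oxo-1,3-oxazolidin-3-yl]-2-oxoethyl}phosphonate (LiCl, i-Pr2NEt, MeCN) should give (4S)-4-benzyl-3-[(2E)-3-{2-[(2R)-4-chlorobutan-2-yl]-3,4-dimethoxyphenyl}prop-2-enoyl]-1,3-oxazolidin-2-one F1. NaI in butan-2-one then gives the corresponding iodide F2. Bu3SnH with Et3B/O2 and MgBr2·OEt2 in CH2Cl2 at −78 °C closes the same C7–C8 bond by a chelate-controlled 6-exo radical conjugate addition, the auxiliary shielding one face of the β-carbon and the trans preference of ring B reinforcing it, to give (4S)-4-benzyl-3-{[(1S,4R)-5,6-dimethoxy-4-methyl-1,2,3,4-tetrahydronaphthalen-1-yl]acetyl}-1,3-oxazolidin-2-one F3. In parallel, oxidation of borane 14 with NaBO3·4H2O gives (2S)-5-hydroxy-2-methylpentyl 2,2-dimethylpropanoate F4, and Tf2O/2,6-lutidine converts it into the triflate F5. Evans alkylation of the sodium enolate of F3 (NaN(SiMe3)2, THF, −78 °C) with F5 sets C2' under auxiliary control and gives the alkylated imide F6. LiAlH4 then removes the auxiliary and the pivalate and delivers diol 18.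

2. Step 14. Lateral (benzylic) deprotonation may compete with ring metalation, or the methoxy-directed metalation may be too slow. The fallback sets out from 19 and comes back at aryllithium 20 and hence acid 21. Electrophilic bromination (NBS, MeCN, 0 °C) ortho to the unhindered methoxy group should give (1S,4R)-1-[(2S,6S)-1,7-bis{[tert-butyl(dimethyl)silyl]oxy}-6-methylheptan-2-yl]-7-bromo-5,6-dimethoxy-4-methyl-1,2,3,4-tetrahydronaphthalene F7. Bromine–lithium exchange (t-BuLi, THF, −78 °C) then generates 20 at a defined position and at low temperature, and CO2 gives 21.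

3. Step 15. The primary alkyl borates may be converted into bromides, or the hindered methoxy group may cleave incompletely at the low temperature this requires. The fallback sets out from 21 and comes back at target 22. Aqueous HCl in THF removes the silyl groups to give (5R,8S)-8-[(2S,6S)-1,7-dihydroxy-6-methylheptan-2-yl]-3,4-dimethoxy-5-methyl-5,6,7,8-tetrahydronaphthalene-2-carboxylic acid F8. Ac2O/pyridine/DMAP gives its diacetate F9. BBr3 (CH2Cl2, −78 °C → rt) can now be run to completion with the alcohols masked as esters and gives the catechol diacetate F10. K2CO3 in degassed MeOH removes the acetates and gives 22.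

**Further compounds**

F1 | step 11 | (4S)-4-benzyl-3-[(2E)-3-{2-[(2R)-4-chlorobutan-2-yl]-3,4-dimethoxyphenyl}prop-2-enoyl]-1,3-oxazolidin-2-one | ClCC[C@@H](C)c1c(/C=C/C(=O)N2[C@@H](Cc3ccccc3)COC2=O)ccc(OC)c1OC
F2 | step 11 | (4S)-4-benzyl-3-[(2E)-3-{2-[(2R)-4-iodobutan-2-yl]-3,4-dimethoxyphenyl}prop-2-enoyl]-1,3-oxazolidin-2-one | ICC[C@@H](C)c1c(/C=C/C(=O)N2[C@@H](Cc3ccccc3)COC2=O)ccc(OC)c1OC
F3 | step 11 | (4S)-4-benzyl-3-{[(1S,4R)-5,6-dimethoxy-4-methyl-1,2,3,4-tetrahydronaphthalen-1-yl]acetyl}-1,3-oxazolidin-2-one | O=C(C[C@@H]1CC[C@@H](C)c2c1ccc(OC)c2OC)N3[C@@H](Cc4ccccc4)COC3=O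
F4 | step 11 | (2S)-5-hydroxy-2-methylpentyl 2,2-dimethylpropanoate | C[C@H](COC(=O)C(C)(C)C)CCCO
F5 | step 11 | (2S)-2-methyl-5-{[(trifluoromethyl)sulfonyl]oxy}pentyl 2,2-dimethylpropanoate | C[C@H](COC(=O)C(C)(C)C)CCCOS(=O)(=O)C(F)(F)F
F6 | step 11 | (2S,6S)-7-[(4S)-4-benzyl-2-oxo-1,3-oxazolidin-3-yl]-6-[(1S,4R)-5,6-dimethoxy-4-methyl-1,2,3,4-tetrahydronaphthalen-1-yl]-2-methyl-7-oxoheptyl 2,2-dimethylpropanoate | C[C@H](COC(=O)C(C)(C)C)CCC[C@H](C(=O)N1[C@@H](Cc2ccccc2)COC1=O)[C@@H]3CC[C@@H](C)c4c3ccc(OC)c4OC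
F7 | step 14 | (1S,4R)-1-[(2S,6S)-1,7-bis{[tert-butyl(dimethyl)silyl]oxy}-6-methylheptan-2-yl]-7-bromo-5,6-dimethoxy-4-methyl-1,2,3,4-tetrahydronaphthalene | C[C@H](CO[Si](C)(C)C(C)(C)C)CCC[C@H](CO[Si](C)(C)C(C)(C)C)[C@@H]1CC[C@@H](C)c2c1cc(Br)c(OC)c2OC
F8 | step 15 | (5R,8S)-8-[(2S,6S)-1,7-dihydroxy-6-methylheptan-2-yl]-3,4-dimethoxy-5-methyl-5,6,7,8-tetrahydronaphthalene-2-carboxylic acid | C[C@H](CO)CCC[C@H](CO)[C@@H]1CC[C@@H](C)c2c1cc(C(=O)O)c(OC)c2OC
F9 | step 15 | (5R,8S)-8-[(2S,6S)-1,7-bis(acetyloxy)-6-methylheptan-2-yl]-3,4-dimethoxy-5-methyl-5,6,7,8-tetrahydronaphthalene-2-carboxylic acid | C[C@H](COC(C)=O)CCC[C@H](COC(C)=O)[C@@H]1CC[C@@H](C)c2c1cc(C(=O)O)c(OC)c2OC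
F10 | step 15 | (5R,8S)-8-[(2S,6S)-1,7-bis(acetyloxy)-6-methylheptan-2-yl]-3,4-dihydroxy-5-methyl-5,6,7,8-tetrahydronaphthalene-2-carboxylic acid | C[C@H](COC(C)=O)CCC[C@H](COC(C)=O)[C@@H]1CC[C@@H](C)c2c1cc(C(=O)O)c(O)c2O
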